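The earlier runs and the new flask come from a simulation from invented constants.

My unit was the fraction of the substrate charged per minute, and the question was which of these differently fed flasks ends with the most target.

| setting | north | south | north-east | south-east | zeta | beta | gamma | epsilon |
|---|---|---|---|---|---|---|---|---|
| substrate | 0.050 M | 0.050 M | 0.050 M | 0.075 M | 0.050 M | 0.050 M | 0.050 M (fed, over 25 min) | 0.050 M |
| reagent | 0.035 M | 0.018 M | 0.070 M | 0.035 M | 0.0350 M (fed, over 6.0 min) | 0.0350 M | 0.0350 M | 0.0350 M (fed, over 25 min) |
| remark | run made earlier | run made earlier | run made earlier | run made earlier | all else is in the flask from the start; the feed brings no volume worth counting | everything together at the start | all else is in the flask from the start; the feed brings no volume worth counting | all else is in the flask from the start; the feed brings no volume worth counting |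
| time |  |  |  |  | 40 min | 40 min | 40 min | 40 min |

| run | time / min | target / % |
|---|---|---|
| north | 2.00 | 5.1 |
| north | 4.00 | 11.9 |
| north | 10.0 | 29.1 |
| north | 25.0 | 44.4 |
| south | 3.00 | 4.7 |
| south | 8.00 | 15.1 |
| south | 15.0 | 20.5 |
| south | 40.0 | 25.2 |
| north-east | 5.00 | 24.5 |
| north-east | 15.0 | 53.1 |
| north-east | 25.0 | 59.7 |
| north-east | 40.0 | 63.0 |
| south-east | 10.0 | 23.9 |
| south-east | 20.0 | 28.1 |
| south-east | 30.0 | 28.8 |
| south-east | 40.0 | 29.5 |

(standard deviation of a reading: 0.5 percentage points)

* the flask with the highest amount of target, in percent of the substrate charged ("all alike" if they lie within 1.5 percentage points) (zeta / beta / gamma / epsilon / all alike)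
* final target, as a percentage of the substrate charged, in zeta
* final target, as a percentage of the substrate charged, in beta
* final target, as a percentage of the substrate charged, in gamma
* final target, as a percentage of the substrate charged, in epsilon

- the analysis behind the earlier runs scatters by 0.5 percentage points, standard deviation

In north-east, with reagent above the substrate charge, target rose at 0.0490 min⁻¹ up to 5.00 min, then at 0.0286 min⁻¹, 0.00660 min⁻¹ and 0.00220 min⁻¹. These are slowings by factors of 1.71, 4.33 and 3.00, together 22.3, so I froze the end near the reading 63.0%.

I read the remainder as substrate lost, together with reagent, one to one, by a route that grows with c(reagent). This gave my waste ratio 8.39 L mol⁻¹, lost over useful substrate per unit c(reagent), with c(reagent) frozen at its charge; it is a selectivity factor. For south it gave a lost share of 13.1%, and the gap between charge ratio and last reading was 11 percentage points.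

I took substrate to last about 5.00 min and froze c(reagent) at half of what the feed had delivered by then: 0.00350 M in epsilon, 0.0146 M in zeta. Lost shares followed: 2.85% in epsilon, 10.9% in zeta, 22.7% in beta. Subtracted from the charge ratio, they left rough estimates of long-run target of 67.1%, 59.1% and 47.3%, so I ranked epsilon above zeta and beta.

The forecast differed: gamma highest, with zeta 48%, beta 48.5%, gamma 52.5%, epsilon 43%, holding that “The long reagent feed has the same selectivity but finishes late”.

The flasks gave zeta 57.6%, beta 48.3%, gamma 47.5% and epsilon 61.2%, so epsilon stood highest.

    substrate + reagent → side product (k = 2.50 L mol⁻¹ min⁻¹)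
    substrate → intermediate (k = 0.250 min⁻¹)
    reagent + intermediate → target (k = 4.20 L mol⁻¹ min⁻¹)

At 2.66 min in epsilon, substrate went to intermediate 33 times as fast as to side product. Epsilon's side product stood at 3.16% against my 2.85%, and beta's at 19.7% against my 22.7%.

For the neighbour of epsilon with 0.060 M of reagent, the same reckoning froze c(reagent) at 0.00600 M and gave a lost share of 4.79%. The computed side product there was 5.31%.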